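**Retrosynthetic overview**

1. The target is a trans-fused decalin (ring A: C1–C5, C10; ring B: C5–C10). The two (Z)-enoates come last from hex-2-ynoates (Lindlar); the C9 ester by Mitsunobu inversion, the C8 hydroxyl by Rubottom oxidation and the C7 isopropenyl group by cuprate addition to a 7-en-9-one.
2. The strategy rests on one feature: the C3 carbinol is joined to C10 through C2 and C1. C2 is therefore the γ-carbon of the C9-ketone dienolate (O–C9=C10–C1=C2), and C3 can be an aldehyde on the C4 arm of quaternary C5. Ring A is closed at C2–C3 by an intramolecular vinylogous aldol.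
3. During the closure C4 carries a phenylselanyl group. This makes the aldehyde non-enolisable and stores the C4=C15 alkene, so C4 is set afterwards by hydrogenation anti to the C5 methyl; C10 is set by Li/NH3.
4. Ring B is bought (3-methylcyclohexenone) and is elaborated first: enantioselective conjugate addition of the C15–C4–C3 alkenyl unit creates C5, and an aldol with acetaldehyde at C10 brings C1–C2. Ring A is formed second.

Key step: step 8

Remark: eremophilane numbering is used (C14 = methyl on C5, C15 = methyl on C4, C11–C13 = isopropenyl on C7) and α is the face of the C5 methyl group. Compounds 7–16 are carried as mixtures at centres or alkene geometries that are erased later, as stated in their names; compound 1 is taken as purchased.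

**Step 1**
Reactants: 1 tert-butyldimethyl(prop-2-yn-1-yloxy)silane; 2 3-methylcyclohex-2-en-1-one
Product: 5 (S)-tert-butyldimethyl{2-[1-methyl-3-(triethylsilyloxy)cyclohex-2-en-1-yl]allyloxy}silane, via alkenylalane 3 (not isolated), via aluminium enolate 4 (not isolated)
Conditions: 1, i-Bu2AlH, Ni(dppp)Cl2 (3 mol%), THF, 0 → 22 °C; then 2, CuCl2·2H2O (5 mol%), chiral sulfonate-bearing NHC–silver complex [(NHC)Ag]2 (2.5 mol%), THF, −78 → −15 °C; then Et3SiOTf, −78 → 0 °C
Reagents that add atoms: triethylsilyl trifluoromethanesulfonate, CC[Si](CC)(CC)OS(=O)(=O)C(F)(F)F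
Why: Ni-catalysed α-selective hydroalumination puts aluminium on the internal alkyne carbon, and the chiral NHC–Cu catalyst then transfers this alkenyl group (in preference to isobutyl) to the β-carbon of 2 in an enantioselective conjugate addition that creates quaternary C5 (ligand antipode chosen for the S configuration), the aluminium enolate being O-silylated so that the C9–C10 enol ether is regiodefined.

**Step 2**
Reactants: 5; 6 acetaldehyde
Product: 7 (3S)-2-(1-hydroxyethyl)-3-methyl-3-[3-(tert-butyldimethylsilyloxy)prop-1-en-2-yl]cyclohexan-1-one (mixture at C2 and at the carbinol)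
Conditions: 6 (3 equiv), TiCl4 (1.05 equiv), CH2Cl2, −78 °C; then aq. NaHCO3
Reagents that add atoms: acetaldehyde (6), CC=O
Why: Mukaiyama aldol, in which the TiCl4-activated aldehyde is attacked by C10, the only nucleophilic carbon of the regiodefined enol ether, installing C1 and C2; the new centres are left uncontrolled because both become sp2 in step 4.

**Step 3**
Reactants: 7
Product: 8 (3R)-2-(1-hydroxyethyl)-3-methyl-3-[1-(tert-butyldimethylsilyloxy)propan-2-yl]cyclohexan-1-one (diastereomer mixture)
Conditions: H2 (1 atm), 5% Pt/C, EtOAc, rt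
Reagents that add atoms: none
Why: Heterogeneous hydrogenation saturates the 1,1-disubstituted alkene while ketone, hydroxyl and silyl ether survive; C4 forms as both epimers, which is harmless because C4 is made quaternary in step 7 and sp2 in step 9.

**Step 4**
Reactants: 8
Product: 10 (3R)-2-ethylidene-3-methyl-3-[1-(tert-butyldimethylsilyloxy)propan-2-yl]cyclohexan-1-one (E/Z and C4 mixture), via mesylate 9 (not isolated)
Conditions: MsCl, Et3N, CH2Cl2, 0 °C; then DBU, 0 °C → rt
Reagents that add atoms: none
Why: Mesylation followed by E1cB elimination through the C10 enolate gives the conjugated 2-ethylidene ketone; its geometry is irrelevant because it is lost in the dienolate of step 8.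

**Step 5**
Reactants: 10
Product: 11 (3R)-2-ethylidene-3-(1-hydroxypropan-2-yl)-3-methylcyclohexan-1-one (E/Z and C4 mixture)
Conditions: HF·pyridine, pyridine, THF, 0 °C → rt
Reagents that add atoms: none
Why: Fluoride cleaves the primary silyl ether (desilylation), and the buffered acidic medium avoids base-induced conjugate addition of the freed alcohol to the enone.

**Step 6**
Reactants: 11
Product: 12 (3R)-2-[(E)-ethylidene]-3-methyl-3-[(2R)-1-oxopropan-2-yl]cyclohexan-1-one, obtained together with its (2S)-epimer and Z isomer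
Conditions: Dess–Martin periodinane, NaHCO3, CH2Cl2, 0 °C → rt
Reagents that add atoms: none
Why: Periodinane oxidation of the primary alcohol stops at the aldehyde under buffered conditions and leaves the enone untouched.

**Step 7**
Reactants: 12
Product: 13 (3S)-2-ethylidene-3-methyl-3-[1-oxo-2-(phenylselanyl)propan-2-yl]cyclohexan-1-one (both C4 epimers)
Conditions: PhSeCl (1.05 equiv), EtOAc, 0 °C → rt
Reagents that add atoms: benzeneselenenyl chloride, Cl[Se]c1ccccc1
Why: Electrophilic α-selenenylation through the aldehyde enol (the hindered conjugated ketone enolises more slowly) makes C4 quaternary, which blocks enolisation of the aldehyde in step 8 and stores the C4=C15 alkene in latent form; the configuration at C4 is immaterial.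

**Step 8**
Reactants: 13
Product: 15 3β-hydroxy-4-(phenylselanyl)-4,5α-dimethyl-11,12,13-trinoreremophil-1(10)-en-9-one (both C4 epimers), via potassium dienolate 14 (not isolated)
Conditions: t-BuOK (0.3 equiv), t-BuOH/THF (1:4), 0.02 M, 0 °C → rt, held until the C3 epimer ratio no longer changes; AcOH quench
Reagents that add atoms: none
Why: The alkoxide reversibly removes a γ-proton from C2 of the 2-ethylidene ketone to give the extended dienolate 14 (O–C9=C10–C1=C2), in which rotation about C10–C1 erases the alkene geometry, and its γ-carbon adds to the C3 aldehyde; the closest known reaction type is the base-mediated γ-selective intramolecular vinylogous aldol addition of enones onto tethered aldehydes. Ring A closes by forming C2–C3 in a 6-(enolendo)-exo-trig mode, which restores the conjugated 1(10)-en-9-one. The one new stereocentre that is kept, C3, is set under thermodynamic control by C5: the aldol is reversible under alkoxide catalysis, the 3β-alcohol has a pseudo-equatorial hydroxyl, and the 3α-epimer would place it 1,3-diaxial to the axial C5 methyl group. The step needs γ-selectivity over α and α′: attack from C10 would give a cyclobutanol, and the aldol of the kinetic C8 enolate gives a strained bicyclo[2.2.2]octanol that reverts by retro-aldol, so the fused δ-hydroxy enone is the thermodynamic sink. The phenylselanyl group leaves the aldehyde without an α-hydrogen, so it can act only as the electrophile, and it avoids the conjugate-addition pathway that an α-methylene aldehyde would open; both C4 epimers converge in step 9.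

**Step 9**
Reactants: 15
Product: 17 3β-hydroxy-5α-methyl-11,12,13-trinoreremophila-1(10),4(15)-dien-9-one, via selenoxide 16 (not isolated)
Conditions: 30% H2O2, pyridine, CH2Cl2, 0 °C → rt
Reagents that add atoms: none
Why: Oxidation to the selenoxide is followed by syn-elimination, which proceeds toward the C15 methyl group (C5 bears no hydrogen and elimination toward a carbinol carbon is disfavoured), so both C4 epimers give the 4(15)-alkene.

**Step 10**
Reactants: 17
Product: 18 3β-hydroxy-4α,5α-dimethyl-11,12,13-trinoreremophil-1(10)-en-9-one, i.e. (4aR,5R,6R)-6-hydroxy-4a,5-dimethyl-3,4,4a,5,6,7-hexahydronaphthalen-1(2H)-one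
Conditions: H2 (1 atm), [Ir(cod)(PCy3)(py)]PF6 (3 mol%), CH2Cl2, 0 °C
Reagents that add atoms: none
Why: Homogeneous hydrogenation with the cationic iridium catalyst adds hydrogen to the 1,1-disubstituted alkene from the β-face, which is opposite the axial C5 methyl group and is the side of the coordinating 3β-hydroxyl, so C15 ends up α (cis to C14); the conjugated trisubstituted C1=C10 bond reacts much more slowly.

**Step 11**
Reactants: 18
Product: 19 3β-(triethylsilyloxy)-4α,5α-dimethyl-11,12,13-trinoreremophil-1(10)-en-9-one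
Conditions: Et3SiCl, imidazole, CH2Cl2, 0 °C → rt
Reagents that add atoms: chlorotriethylsilane, CC[Si](Cl)(CC)CC
Why: Silylation gives an ether that survives dissolving metal, amide base and cuprate, yet is more labile than the later C8 tert-butyldimethylsilyl ether.

**Step 12**
Reactants: 19
Product: 21 3β-(triethylsilyloxy)-4α,5α-dimethyl-11,12,13-trinor-10βH-eremophilan-9-one (trans-fused), via lithium enolate 20 (not isolated)
Conditions: Li, NH3(l)/THF, t-BuOH (1.0 equiv), −78 °C; then solid NH4Cl
Reagents that add atoms: none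
Why: Dissolving-metal (Birch-type) reduction of the enone gives the C9–C10 enolate, which is protonated at C10 on the β-face, anti to the axial C5 methyl, to give the trans-fused decalone; this is expected to be the more stable C10 epimer as well, so brief base treatment would correct any cis isomer.

**Step 13**
Reactants: 21
Product: 23 3β-(triethylsilyloxy)-4α,5α-dimethyl-11,12,13-trinor-10βH-eremophil-7-en-9-one, via trimethylsilyl enol ether 22 (not isolated)
Conditions: LiN(i-Pr)2, THF, −78 °C; Me3SiCl; then Pd(OAc)2 (1.1 equiv), MeCN, rt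
Reagents that add atoms: none
Why: Kinetic deprotonation occurs at the C8 methylene rather than the ring-fusion methine C10, and Saegusa–Ito oxidation of the silyl enol ether introduces the C7=C8 double bond.

**Step 14**
Reactants: 23; 24 isopropenylmagnesium bromide
Product: 25 7β-isopropenyl-3β-(triethylsilyloxy)-9-(trimethylsilyloxy)-10βH-eremophila-8,11-diene
Conditions: 24 (2 equiv), CuBr·SMe2 (0.2 equiv), Me3SiCl (3 equiv), THF, −78 → −40 °C; Et3N, aq. NaHCO3
Reagents that add atoms: isopropenylmagnesium bromide (24), C=C(C)[Mg]Br; chlorotrimethylsilane, C[Si](C)(C)Cl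
Why: Copper-catalysed conjugate addition, accelerated by the silyl chloride, delivers the isopropenyl group to C7 from the β-face because the α-face trajectory is 1,3-diaxial to the C5 methyl group, and the enolate is trapped as the C8–C9 silyl enol ether.

**Step 15**
Reactants: 25
Product: 27 8β-hydroxy-7β-isopropenyl-3β-(triethylsilyloxy)-10βH-eremophil-11-en-9-one, via silyloxy epoxide 26 (not isolated)
Conditions: dimethyldioxirane (1.05 equiv, acetone), CH2Cl2, −78 → −40 °C; then citric acid, MeOH, 0 °C
Reagents that add atoms: dimethyldioxirane, CC1(C)OO1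
Why: Rubottom oxidation, in which the electron-rich enol ether is epoxidised far faster than the isopropenyl group and from the β-face opposite the C5 methyl (axial attack at C8); mild acidic methanolysis then gives the axial 8β-hydroxy ketone without base that could epimerise C8.

**Step 16**
Reactants: 27
Product: 28 8β-(tert-butyldimethylsilyloxy)-7β-isopropenyl-3β-(triethylsilyloxy)-10βH-eremophil-11-en-9-one
Conditions: t-BuMe2SiOTf, 2,6-lutidine, CH2Cl2, −78 → 0 °C
Reagents that add atoms: tert-butyldimethylsilyl trifluoromethanesulfonate, CC(C)(C)[Si](C)(C)OS(=O)(=O)C(F)(F)F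
Why: The silyl triflate silylates the hindered axial hydroxyl at low temperature and gives an ether that tolerates the hydride, Mitsunobu and mild-acid steps that follow.

**Step 17**
Reactants: 28
Product: 29 8β-(tert-butyldimethylsilyloxy)-7β-isopropenyl-3β-(triethylsilyloxy)-10βH-eremophil-11-en-9α-ol
Conditions: NaBH4, MeOH/THF, 0 °C
Reagents that add atoms: none
Why: Hydride reduction from the β-face, because the axial α-face trajectory at C9 is blocked by the syn-axial C5 methyl group (as in 6-oxo-5α-steroids), should give the axial 9α-alcohol, trans-diaxial to the C8 silyloxy group.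

**Step 18**
Reactants: 29; 30 hex-2-ynoic acid
Product: 31 8β-(tert-butyldimethylsilyloxy)-7β-isopropenyl-3β-(triethylsilyloxy)-10βH-eremophil-11-en-9β-yl hex-2-ynoate
Conditions: 30 (3 equiv), PPh3, DIAD, toluene, 0 °C → rt
Reagents that add atoms: hex-2-ynoic acid (30), CCCC#CC(=O)O
Why: Mitsunobu reaction, in which the alkoxyphosphonium ion of the axial 9α-alcohol is displaced by the acidic alkynoate with inversion to give the equatorial 9β-ester; the C8 silyl ether cannot participate.

**Step 19**
Reactants: 31
Product: 32 8β-(tert-butyldimethylsilyloxy)-3β-hydroxy-7β-isopropenyl-10βH-eremophil-11-en-9β-yl hex-2-ynoate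
Conditions: PPTS (0.2 equiv), MeOH/CH2Cl2, 0 °C → rt
Reagents that add atoms: none
Why: Acid-catalysed methanolysis removes the unhindered triethylsilyl ether selectively; the hindered secondary tert-butyldimethylsilyl ether and the ynoate are stable under these conditions.

**Step 20**
Reactants: 32; 30 hex-2-ynoic acid
Product: 33 8β-(tert-butyldimethylsilyloxy)-7β-isopropenyl-10βH-eremophil-11-ene-3β,9β-diyl bis(hex-2-ynoate)
Conditions: 30 (1.5 equiv), DCC, DMAP (5 mol%), CH2Cl2, 0 °C
Reagents that add atoms: hex-2-ynoic acid (30), CCCC#CC(=O)O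
Why: Steglich esterification acylates the equatorial C3 hydroxyl, the only free hydroxyl group, with retention.

**Step 21**
Reactants: 33
Product: 34 8β-hydroxy-7β-isopropenyl-10βH-eremophil-11-ene-3β,9β-diyl bis(hex-2-ynoate)
Conditions: HF·pyridine, pyridine, THF, 0 °C → rt
Reagents that add atoms: none
Why: Buffered fluoride desilylation cleaves the remaining silyl ether under mildly acidic conditions that should not promote acyl migration from O9 to the cis O8 and that leave the ynoates and the isopropenyl group intact.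

**Step 22**
Reactants: 34
Product: 35 target, (3R,4R,5R,7S,8R,9S,10R)-8β-hydroxy-7β-isopropenyl-10βH-eremophil-11-ene-3β,9β-diyl bis[(2Z)-hex-2-enoate]
Conditions: H2 (1 atm), Lindlar catalyst (Pd/CaCO3 poisoned with Pb(OAc)2), quinoline, EtOAc, rt
Reagents that add atoms: none
Why: Lindlar semihydrogenation adds hydrogen syn to both conjugated alkynes and gives the two (Z)-enoates, while the 1,1-disubstituted isopropenyl alkene is not reduced on the poisoned catalyst.

**Compound list**

1 | tert-butyldimethyl(prop-2-yn-1-yloxy)silane | C#CCO[Si](C)(C)C(C)(C)C | starting material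
2 | 3-methylcyclohex-2-en-1-one | CC1=CC(=O)CCC1 | starting material
3 | diisobutyl[3-(tert-butyldimethylsilyloxy)prop-1-en-2-yl]alane | C=C(CO[Si](C)(C)C(C)(C)C)[Al](CC(C)C)CC(C)C | intermediate (not isolated)
4 | diisobutylaluminium enolate of (S)-3-methyl-3-[3-(tert-butyldimethylsilyloxy)prop-1-en-2-yl]cyclohexanone | C1C[C@](C)(C(=C)CO[Si](C)(C)C(C)(C)C)C=C(O[Al](CC(C)C)CC(C)C)C1 | intermediate (not isolated)
5 | (S)-tert-butyldimethyl{2-[1-methyl-3-(triethylsilyloxy)cyclohex-2-en-1-yl]allyloxy}silane | C1C[C@](C)(C(=C)CO[Si](C)(C)C(C)(C)C)C=C(O[Si](CC)(CC)CC)C1 | intermediate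
6 | acetaldehyde | CC=O | starting material
7 | (3S)-2-(1-hydroxyethyl)-3-methyl-3-[3-(tert-butyldimethylsilyloxy)prop-1-en-2-yl]cyclohexan-1-one (mixture at C2 and carbinol) | C1C[C@](C)(C(=C)CO[Si](C)(C)C(C)(C)C)C(C(C)O)C(=O)C1 | intermediate
8 | (3R)-2-(1-hydroxyethyl)-3-methyl-3-[1-(tert-butyldimethylsilyloxy)propan-2-yl]cyclohexan-1-one (diastereomer mixture) | C1C[C@](C)(C(C)CO[Si](C)(C)C(C)(C)C)C(C(C)O)C(=O)C1 | intermediate
9 | methanesulfonate of 8 | C1C[C@](C)(C(C)CO[Si](C)(C)C(C)(C)C)C(C(C)OS(C)(=O)=O)C(=O)C1 | intermediate (not isolated)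
10 | (3R)-2-ethylidene-3-methyl-3-[1-(tert-butyldimethylsilyloxy)propan-2-yl]cyclohexan-1-one (E drawn; E/Z and C4 mixture) | C1C[C@](C)(C(C)CO[Si](C)(C)C(C)(C)C)/C(=C\C)C(=O)C1 | intermediate
11 | (3R)-2-ethylidene-3-(1-hydroxypropan-2-yl)-3-methylcyclohexan-1-one (E drawn; E/Z and C4 mixture) | C1C[C@](C)(C(C)CO)/C(=C\C)C(=O)C1 | intermediate
12 | (3R)-2-[(E)-ethylidene]-3-methyl-3-[(2R)-1-oxopropan-2-yl]cyclohexan-1-one (drawn isomer; its (2S)-epimer and Z isomer accompany it) | C1C[C@](C)([C@@H](C)C=O)/C(=C\C)C(=O)C1 | intermediate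
13 | (3S)-2-ethylidene-3-methyl-3-[1-oxo-2-(phenylselanyl)propan-2-yl]cyclohexan-1-one (E drawn; both C4 epimers) | C1C[C@](C)(C(C)([Se]c2ccccc2)C=O)/C(=C\C)C(=O)C1 | intermediate
14 | potassium dienolate of 13 (O–C9=C10–C1=C2) | C1C[C@](C)(C(C)([Se]c2ccccc2)C=O)C(C=C)=C([O-])C1.[K+] | intermediate (not isolated)
15 | 3β-hydroxy-4-(phenylselanyl)-4,5α-dimethyl-11,12,13-trinoreremophil-1(10)-en-9-one (both C4 epimers) | C1C[C@]2(C)C(C)([Se]c3ccccc3)[C@H](O)CC=C2C(=O)C1 | intermediate
16 | Se-oxide of 15 | C1C[C@]2(C)C(C)([Se](=O)c3ccccc3)[C@H](O)CC=C2C(=O)C1 | intermediate (not isolated)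
17 | 3β-hydroxy-5α-methyl-11,12,13-trinoreremophila-1(10),4(15)-dien-9-one | C1C[C@]2(C)C(=C)[C@H](O)CC=C2C(=O)C1 | intermediate
18 | 3β-hydroxy-4α,5α-dimethyl-11,12,13-trinoreremophil-1(10)-en-9-one | C1C[C@]2(C)[C@@H](C)[C@H](O)CC=C2C(=O)C1 | intermediate
19 | 3β-(triethylsilyloxy)-4α,5α-dimethyl-11,12,13-trinoreremophil-1(10)-en-9-one | C1C[C@]2(C)[C@@H](C)[C@H](O[Si](CC)(CC)CC)CC=C2C(=O)C1 | intermediate
20 | lithium 9(10)-enolate from 19 | C1C[C@]2(C)[C@@H](C)[C@H](O[Si](CC)(CC)CC)CCC2=C([O-])C1.[Li+] | intermediate (not isolated)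
21 | 3β-(triethylsilyloxy)-4α,5α-dimethyl-11,12,13-trinor-10βH-eremophilan-9-one | C1C[C@]2(C)[C@@H](C)[C@H](O[Si](CC)(CC)CC)CC[C@H]2C(=O)C1 | intermediate
22 | 3β-(triethylsilyloxy)-9-(trimethylsilyloxy)-4α,5α-dimethyl-11,12,13-trinor-10βH-eremophil-8-ene | C1C[C@]2(C)[C@@H](C)[C@H](O[Si](CC)(CC)CC)CC[C@H]2C(O[Si](C)(C)C)=C1 | intermediate (not isolated)
23 | 3β-(triethylsilyloxy)-4α,5α-dimethyl-11,12,13-trinor-10βH-eremophil-7-en-9-one | C=1C[C@]2(C)[C@@H](C)[C@H](O[Si](CC)(CC)CC)CC[C@H]2C(=O)C=1 | intermediate
24 | isopropenylmagnesium bromide | C=C(C)[Mg]Br | starting material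
25 | 7β-isopropenyl-3β-(triethylsilyloxy)-9-(trimethylsilyloxy)-10βH-eremophila-8,11-diene | C=C(C)[C@@H]1C[C@]2(C)[C@@H](C)[C@H](O[Si](CC)(CC)CC)CC[C@H]2C(O[Si](C)(C)C)=C1 | intermediate
26 | 8β,9β-epoxy-7β-isopropenyl-3β-(triethylsilyloxy)-9α-(trimethylsilyloxy)-10βH-eremophil-11-ene | C=C(C)[C@@H]1C[C@]2(C)[C@@H](C)[C@H](O[Si](CC)(CC)CC)CC[C@H]2[C@]3(O[Si](C)(C)C)O[C@H]13 | intermediate (not isolated)
27 | 8β-hydroxy-7β-isopropenyl-3β-(triethylsilyloxy)-10βH-eremophil-11-en-9-one | C=C(C)[C@@H]1C[C@]2(C)[C@@H](C)[C@H](O[Si](CC)(CC)CC)CC[C@H]2C(=O)[C@@H]1O | intermediate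
28 | 8β-(tert-butyldimethylsilyloxy)-7β-isopropenyl-3β-(triethylsilyloxy)-10βH-eremophil-11-en-9-one | C=C(C)[C@@H]1C[C@]2(C)[C@@H](C)[C@H](O[Si](CC)(CC)CC)CC[C@H]2C(=O)[C@@H]1O[Si](C)(C)C(C)(C)C | intermediate
29 | 8β-(tert-butyldimethylsilyloxy)-7β-isopropenyl-3β-(triethylsilyloxy)-10βH-eremophil-11-en-9α-ol | C=C(C)[C@@H]1C[C@]2(C)[C@@H](C)[C@H](O[Si](CC)(CC)CC)CC[C@H]2[C@@H](O)[C@@H]1O[Si](C)(C)C(C)(C)C | intermediate
30 | hex-2-ynoic acid | CCCC#CC(=O)O | starting material
31 | 8β-(tert-butyldimethylsilyloxy)-7β-isopropenyl-3β-(triethylsilyloxy)-10βH-eremophil-11-en-9β-yl hex-2-ynoate | C=C(C)[C@@H]1C[C@]2(C)[C@@H](C)[C@H](O[Si](CC)(CC)CC)CC[C@H]2[C@H](OC(=O)C#CCCC)[C@@H]1O[Si](C)(C)C(C)(C)C | intermediate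
32 | 8β-(tert-butyldimethylsilyloxy)-3β-hydroxy-7β-isopropenyl-10βH-eremophil-11-en-9β-yl hex-2-ynoate | C=C(C)[C@@H]1C[C@]2(C)[C@@H](C)[C@H](O)CC[C@H]2[C@H](OC(=O)C#CCCC)[C@@H]1O[Si](C)(C)C(C)(C)C | intermediate
33 | 8β-(tert-butyldimethylsilyloxy)-7β-isopropenyl-10βH-eremophil-11-ene-3β,9β-diyl bis(hex-2-ynoate) | C=C(C)[C@@H]1C[C@]2(C)[C@@H](C)[C@H](OC(=O)C#CCCC)CC[C@H]2[C@H](OC(=O)C#CCCC)[C@@H]1O[Si](C)(C)C(C)(C)C | intermediate
34 | 8β-hydroxy-7β-isopropenyl-10βH-eremophil-11-ene-3β,9β-diyl bis(hex-2-ynoate) | C=C(C)[C@@H]1C[C@]2(C)[C@@H](C)[C@H](OC(=O)C#CCCC)CC[C@H]2[C@H](OC(=O)C#CCCC)[C@@H]1O | intermediate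
35 | (3R,4R,5R,7S,8R,9S,10R)-8β-hydroxy-7β-isopropenyl-10βH-eremophil-11-ene-3β,9β-diyl bis[(2Z)-hex-2-enoate] | C=C(C)[C@@H]1C[C@]2(C)[C@@H](C)[C@H](OC(=O)/C=C\CCC)CC[C@H]2[C@H](OC(=O)/C=C\CCC)[C@@H]1O | target

**Step count and risks**

Total step count: 22. Longest linear sequence: 22 steps (1 and 2 to 35).

The three steps most likely to fail:

Step 8 (key step). The congestion between the selenium-bearing C4 and the new carbinol may hold the retro-aldol equilibrium on the open-chain side. Alternatively the adduct may lose water by E1cB through its own C2 dienolate before the C3 epimers have equilibrated. The fallback sets out from 12 and returns at 18. It gives up the selenium relay: ring A is closed on the less hindered α-methyl aldehyde 12 under equilibrating base (K2CO3 in MeOH, or t-BuOK in t-BuOH), where the free α-hydrogen lets C4 epimerise during the reversible aldol. This should give 18 together with its C4 epimer, 3β-hydroxy-4β,5α-dimethyl-11,12,13-trinoreremophil-1(10)-en-9-one F1. F1 is separated by chromatography and returned to the base, where retro-aldol and epimerisation re-form the mixture. C4 is then sorted by recycling instead of being set by hydrogenation, and steps 7, 9 and 10 are skipped.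

Step 18. Backside attack at the axial C9 carbinol may be too slow next to the axial C8 silyloxy group. E2 elimination toward C10 (anti axial hydrogen) or acylation with retention may then take over. The fallback sets out from 27 and returns at 34; it inverts C9 by neighbouring-group participation instead of an external nucleophile:
- Boc2O and DMAP convert 27 into 8β-(tert-butoxycarbonyloxy)-7β-isopropenyl-3β-(triethylsilyloxy)-10βH-eremophil-11-en-9-one F2.
- NaBH4 gives 8β-(tert-butoxycarbonyloxy)-7β-isopropenyl-3β-(triethylsilyloxy)-10βH-eremophil-11-en-9α-ol F3.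
- Tf2O and pyridine activate the 9α-hydroxyl. The antiperiplanar carbonate oxygen displaces the triflate from the β-face with loss of isobutene, giving the cis-fused 8β,9β-carbonyldioxy-7β-isopropenyl-3β-(triethylsilyloxy)-10βH-eremophil-11-ene F4.
- K2CO3 in MeOH opens the carbonate to 7β-isopropenyl-3β-(triethylsilyloxy)-10βH-eremophil-11-ene-8β,9β-diol F5.
- PPTS in MeOH gives 7β-isopropenyl-10βH-eremophil-11-ene-3β,8β,9β-triol F6.
- Hex-2-ynoic acid 30 (2 equiv), DCC and catalytic DMAP at low temperature should acylate the two equatorial hydroxyls (C3 and C9) and leave the hindered axial C8 hydroxyl, giving 34.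

Step 1. The 2-aluminoallyl silyl ether 3 may lose the silyloxy group by β-elimination (allene formation). Isobutyl transfer or modest enantioselectivity would also erode the step. The fallback sets out from 1 and returns at 5; it reverses the roles, so that the alkenyl group is in place first and the methyl group is added enantioselectively:
- Copper-catalysed α-selective protoboration of 1 (B2pin2, MeOH, (SIMes)CuCl, NaOt-Bu) gives tert-butyldimethyl{[2-(4,4,5,5-tetramethyl-1,3,2-dioxaborolan-2-yl)allyl]oxy}silane F7.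
- Suzuki coupling with commercial 3-bromocyclohex-2-en-1-one (Pd(PPh3)4, K3PO4, dioxane/water) gives 3-[3-(tert-butyldimethylsilyloxy)prop-1-en-2-yl]cyclohex-2-en-1-one F8.
- Copper-catalysed enantioselective 1,4-addition of MeMgBr to this dienone (Cu(OTf)2, chiral NHC ligand of the antipode that gives the S centre, Et2O, −30 °C), with the magnesium enolate trapped by Et3SiOTf, gives 5.

**Further compounds**

F1 | step 8 | 3β-hydroxy-4β,5α-dimethyl-11,12,13-trinoreremophil-1(10)-en-9-one | C1C[C@]2(C)[C@H](C)[C@H](O)CC=C2C(=O)C1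
F2 | step 18 | 8β-(tert-butoxycarbonyloxy)-7β-isopropenyl-3β-(triethylsilyloxy)-10βH-eremophil-11-en-9-one | C=C(C)[C@@H]1C[C@]2(C)[C@@H](C)[C@H](O[Si](CC)(CC)CC)CC[C@H]2C(=O)[C@@H]1OC(=O)OC(C)(C)C
F3 | step 18 | 8β-(tert-butoxycarbonyloxy)-7β-isopropenyl-3β-(triethylsilyloxy)-10βH-eremophil-11-en-9α-ol | C=C(C)[C@@H]1C[C@]2(C)[C@@H](C)[C@H](O[Si](CC)(CC)CC)CC[C@H]2[C@@H](O)[C@@H]1OC(=O)OC(C)(C)C
F4 | step 18 | 8β,9β-carbonyldioxy-7β-isopropenyl-3β-(triethylsilyloxy)-10βH-eremophil-11-ene | C=C(C)[C@@H]1C[C@]2(C)[C@@H](C)[C@H](O[Si](CC)(CC)CC)CC[C@H]2[C@H](OC(=O)O3)[C@@H]13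
F5 | step 18 | 7β-isopropenyl-3β-(triethylsilyloxy)-10βH-eremophil-11-ene-8β,9β-diol | C=C(C)[C@@H]1C[C@]2(C)[C@@H](C)[C@H](O[Si](CC)(CC)CC)CC[C@H]2[C@H](O)[C@@H]1O
F6 | step 18 | 7β-isopropenyl-10βH-eremophil-11-ene-3β,8β,9β-triol | C=C(C)[C@@H]1C[C@]2(C)[C@@H](C)[C@H](O)CC[C@H]2[C@H](O)[C@@H]1O
F7 | step 1 | tert-butyldimethyl{[2-(4,4,5,5-tetramethyl-1,3,2-dioxaborolan-2-yl)allyl]oxy}silane | C=C(CO[Si](C)(C)C(C)(C)C)B1OC(C)(C)C(C)(C)O1
F8 | step 1 | 3-[3-(tert-butyldimethylsilyloxy)prop-1-en-2-yl]cyclohex-2-en-1-one | C=C(CO[Si](C)(C)C(C)(C)C)C1=CC(=O)CCC1
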